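**Retrosynthetic overview**
- The target comes from a bicyclic lactone that still carries the citronellyl side chain; its Me2C=CH end is a masked CH2OH, cleaved and reduced last.
- The bicycle comes from an acyclic (Z)-allenyl aldehyde plus CO. One carbonylative [2+2+1] (allenic hetero-Pauson–Khand) makes C3a–C7a, C3–C2 and C2–O1, so the cyclohexene and the α-methylene lactone close together, steered by the C4 isovalerate already in place.
- The allenyl ester comes from an enynone: CBS reduction sets C4, and SN2′ hydride delivery makes the allene.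
- The enynone comes from a 3-alkyl-4-methyl-5,6-dihydropyran-2-one and methyl propargyl ether. This δ-lactone is only a template that fixes the (Z)-tetrasubstituted alkene and is opened again.
- The template lactone comes from (S)-citronellic acid dianion and 4-silyloxybutan-2-one. Ring order: sacrificial δ-lactone first (opened), then both rings of the target at once.

Assumption: (S)-citronellic acid, 4-hydroxybutan-2-one and methyl propargyl ether are bought as such; the bicycle is numbered as 1-benzofuran-2(3H)-one (O1, C2, C3, C3a, C4–C7, C7a).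

**Step 1**
Reactants: 1 4-hydroxybutan-2-one
Product: 2 4-[(tert-butyldimethylsilyl)oxy]butan-2-one
Conditions: TBSCl, imidazole, CH2Cl2, 0 °C → 23 °C
Reagents that add atoms: tert-butyldimethylsilyl chloride (TBSCl), CC(C)(C)[Si](C)(C)Cl
Why: Imidazole-mediated O-silylation masks the primary alcohol for the enolate step; no stereocenter is involved.

**Step 2**
Reactants: 3 (S)-citronellic acid [(3S)-3,7-dimethyloct-6-enoic acid]; 2 4-[(tert-butyldimethylsilyl)oxy]butan-2-one
Product: 5 5-[(tert-butyldimethylsilyl)oxy]-3-hydroxy-3-methyl-2-[(2S)-6-methylhept-5-en-2-yl]pentanoic acid (C2/C3 diastereomer mixture), via dilithium enediolate 4 (not isolated)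
Conditions: LiN(i-Pr)2 (2.2 equiv), THF, 0 → 23 °C; then 2, −78 → −20 °C; aq. HCl (pH 4)
Reagents that add atoms: none
Why: Aldol addition of the carboxylic acid enediolate (Ivanov type) to the methyl ketone makes the C–C bond that becomes the ring C5=C6 alkene; the two new centers form unselectively and are erased in step 3, and the β-stereocenter of 3 is not touched.

**Step 3**
Reactants: 5 aldol acid
Product: 7 4-methyl-3-[(2S)-6-methylhept-5-en-2-yl]-5,6-dihydro-2H-pyran-2-one, via hydroxy lactone 6 (not isolated)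
Conditions: p-TsOH·H2O (0.2 equiv), MeOH, 23 °C; then toluene, 90 °C, Dean–Stark
Reagents that add atoms: none
Why: Acid-catalysed desilylation and δ-lactonisation, then E1 dehydration of the tertiary β-hydroxy lactone, give the conjugated tetrasubstituted alkene (the thermodynamic isomer), whose cis geometry is enforced by the six-membered ring; isolated trisubstituted alkenes tolerate catalytic TsOH under these conditions.

**Step 4**
Reactants: 7 template dihydropyranone; 8 3-methoxyprop-1-yne (methyl propargyl ether)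
Product: 12 (5Z)-1-methoxy-6-methyl-5-[(2S)-6-methylhept-5-en-2-yl]-8-[(triethylsilyl)oxy]oct-5-en-2-yn-4-one, via lithium methoxypropynide 9 (not isolated), via lithium hemiketalate 10 (not isolated), via ring-opened lithium alkoxide 11 (not isolated)
Conditions: 8, n-BuLi, THF, −78 °C; then 7, −78 → −40 °C; then TESCl, −78 → 0 °C
Reagents that add atoms: chlorotriethylsilane (TESCl), CC[Si](Cl)(CC)CC
Why: Nucleophilic acyl substitution: the alkynyllithium adds once to the lactone carbonyl (the lithium hemiketalate resists a second addition), and silylation of the ring-opened primary alkoxide drains the equilibrium to the open enynone, which keeps the ring-imposed (Z)-alkene.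

**Step 5**
Reactants: 12 TES enynone
Product: 13 (4S,5Z)-1-methoxy-6-methyl-5-[(2S)-6-methylhept-5-en-2-yl]-8-[(triethylsilyl)oxy]oct-5-en-2-yn-4-ol
Conditions: (R)-2-methyl-CBS-oxazaborolidine (C18H20BNO, 1.0 equiv), catecholborane (2 equiv), toluene/CH2Cl2, −78 °C; MeOH, then dilute NaOH wash
Reagents that add atoms: none
Why: Corey–Bakshi–Shibata reduction: the tetrasubstituted alkenyl arm is the large group and the slim alkynyl arm the small one, so the (R)-catalyst delivers hydride to the face that gives the (4S) carbinol under reagent control, independent of the remote side-chain center; catecholborane at −78 °C leaves the alkenes alone.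

**Step 6**
Reactants: 13 (4S)-propargylic alcohol
Product: 14 (4S,5Z)-6-methyl-5-[(2S)-6-methylhept-5-en-2-yl]-8-[(triethylsilyl)oxy]octa-1,2,5-trien-4-ol
Conditions: LiAlH4 (3 equiv), THF, 0 → 40 °C; H2O/NaOH work-up
Reagents that add atoms: none
Why: Alkoxide-directed trans-hydroalumination puts hydride on C3 and aluminium on C2, and β-elimination of methoxide (net SN2′ reduction of a 4-methoxy-2-ynol) gives the terminal allene without touching C4.

**Step 7**
Reactants: 14 allenyl alcohol
Product: 15 (4S,5Z)-6-methyl-5-[(2S)-6-methylhept-5-en-2-yl]-8-[(triethylsilyl)oxy]octa-1,2,5-trien-4-yl 3-methylbutanoate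
Conditions: isovaleryl chloride, pyridine, DMAP (cat.), CH2Cl2, 0 → 23 °C
Reagents that add atoms: 3-methylbutanoyl chloride (isovaleryl chloride), CC(C)CC(=O)Cl
Why: DMAP-catalysed acylation of the secondary alcohol; C4 keeps its configuration because only the O–H bond reacts.

**Step 8**
Reactants: 15 allenyl isovalerate TES ether
Product: 16 (4S,5Z)-6-methyl-5-[(2S)-6-methylhept-5-en-2-yl]-8-oxoocta-1,2,5-trien-4-yl 3-methylbutanoate
Conditions: IBX (2-iodoxybenzoic acid, 3 equiv), DMSO, 23 °C
Reagents that add atoms: none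
Why: IBX in DMSO cleaves a primary triethylsilyl ether and oxidises the freed alcohol in the same flask (tandem desilylation/oxidation), and the neutral medium keeps the skipped C=C out of conjugation with the new aldehyde.

**Step 9**
Reactants: 16 (Z)-allenyl aldehyde
Product: 17 (3aR,4S,7aR)-6-methyl-3-methylidene-5-[(2S)-6-methylhept-5-en-2-yl]-2-oxo-2,3,3a,4,7,7a-hexahydro-1-benzofuran-4-yl 3-methylbutanoate
Conditions: Ru3(CO)12 (5 mol%), CO (20 atm), 1,4-dioxane, 120 °C
Reagents that add atoms: carbon monoxide, [C-]#[O+]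
Why: Allenic hetero-Pauson–Khand reaction (ruthenium-catalysed carbonylative [2+2+1] of the aldehyde C=O, the proximal allene C=C and CO): oxidative cyclisation makes C3a–C7a and CO insertion/reductive elimination closes the lactone, so both rings form at once with the exo-methylene in place; the oxametallacycle enforces the cis ring fusion, and the C4 ester sits pseudoaxial to avoid A(1,2) strain with the C5 side chain so that C3a–C3 forms anti to it (the all-cis alternative needs a 1,3-diaxial O/O contact), which is predicted to give (3aR,7aR).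

**Step 10**
Reactants: 17 bicyclic lactone with citronellyl side chain
Product: 19 (3aR,4S,7aR)-6-methyl-3-methylidene-2-oxo-5-[(2S)-5-oxopentan-2-yl]-2,3,3a,4,7,7a-hexahydro-1-benzofuran-4-yl 3-methylbutanoate, via side-chain diol 18 (not isolated)
Conditions: OsO4 (2 mol%), NMO (1.1 equiv), acetone/H2O, 0 °C; then NaIO4, THF/H2O (pH 7), 23 °C
Reagents that add atoms: N-methylmorpholine N-oxide (oxygen source, relayed through OsO4), C[N+]1([O-])CCOCC1; water, O
Why: Upjohn dihydroxylation should pick the open, electron-rich trisubstituted side-chain alkene over the shielded tetrasubstituted ring alkene and the electron-poor α-methylene, and Malaprade cleavage of the diol with NaIO4 gives the aldehyde; the carbinol center of 18 is destroyed again.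

**Step 11**
Reactants: 19 side-chain aldehyde
Product: 20 (3aR,4S,7aR)-5-[(2S)-5-hydroxypentan-2-yl]-6-methyl-3-methylidene-2-oxo-2,3,3a,4,7,7a-hexahydro-1-benzofuran-4-yl 3-methylbutanoate (CNP0289409.1)
Conditions: NaBH(OAc)3 (2 equiv), THF, 0 → 23 °C
Reagents that add atoms: none
Why: Chemoselective hydride reduction: NaBH(OAc)3 reduces the aldehyde but is too weak to attack the ester, the lactone or the conjugated exo-methylene, and no stereocenter changes.

**Compound list**
1 | 4-hydroxybutan-2-one | CC(=O)CCO | starting material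
2 | 4-[(tert-butyldimethylsilyl)oxy]butan-2-one | CC(=O)CCO[Si](C)(C)C(C)(C)C | intermediate
3 | (3S)-3,7-dimethyloct-6-enoic acid, (S)-citronellic acid | OC(=O)C[C@@H](C)CCC=C(C)C | starting material
4 | dilithium enediolate of 3 | [Li+].[Li+].[O-]C([O-])=C[C@@H](C)CCC=C(C)C | intermediate (not isolated)
5 | 5-[(tert-butyldimethylsilyl)oxy]-3-hydroxy-3-methyl-2-[(2S)-6-methylhept-5-en-2-yl]pentanoic acid (C2/C3 mixture) | OC(=O)C([C@@H](C)CCC=C(C)C)C(C)(O)CCO[Si](C)(C)C(C)(C)C | intermediate
6 | 4-hydroxy-4-methyl-3-[(2S)-6-methylhept-5-en-2-yl]oxan-2-one (C3/C4 mixture) | O=C1OCCC(C)(O)C1[C@@H](C)CCC=C(C)C | intermediate (not isolated)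
7 | 4-methyl-3-[(2S)-6-methylhept-5-en-2-yl]-5,6-dihydro-2H-pyran-2-one | O=C1OCCC(C)=C1[C@@H](C)CCC=C(C)C | intermediate
8 | 3-methoxyprop-1-yne | C#CCOC | starting material
9 | lithium 3-methoxyprop-1-yn-1-ide | [Li+].[C-]#CCOC | intermediate (not isolated)
10 | lithium 2-(3-methoxyprop-1-yn-1-yl)-4-methyl-3-[(2S)-6-methylhept-5-en-2-yl]-5,6-dihydro-2H-pyran-2-olate (C2 mixture) | [Li+].[O-]C1(C#CCOC)OCCC(C)=C1[C@@H](C)CCC=C(C)C | intermediate (not isolated)
11 | lithium (3Z)-8-methoxy-3-methyl-4-[(2S)-6-methylhept-5-en-2-yl]-5-oxooct-3-en-6-yn-1-olate | [Li+].[O-]CC/C(C)=C(\C(=O)C#CCOC)[C@@H](C)CCC=C(C)C | intermediate (not isolated)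
12 | (5Z)-1-methoxy-6-methyl-5-[(2S)-6-methylhept-5-en-2-yl]-8-[(triethylsilyl)oxy]oct-5-en-2-yn-4-one | CC[Si](CC)(CC)OCC/C(C)=C(\C(=O)C#CCOC)[C@@H](C)CCC=C(C)C | intermediate
13 | (4S,5Z)-1-methoxy-6-methyl-5-[(2S)-6-methylhept-5-en-2-yl]-8-[(triethylsilyl)oxy]oct-5-en-2-yn-4-ol | CC[Si](CC)(CC)OCC/C(C)=C(\[C@@H](O)C#CCOC)[C@@H](C)CCC=C(C)C | intermediate
14 | (4S,5Z)-6-methyl-5-[(2S)-6-methylhept-5-en-2-yl]-8-[(triethylsilyl)oxy]octa-1,2,5-trien-4-ol | CC[Si](CC)(CC)OCC/C(C)=C(\[C@@H](O)C=C=C)[C@@H](C)CCC=C(C)C | intermediate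
15 | (4S,5Z)-6-methyl-5-[(2S)-6-methylhept-5-en-2-yl]-8-[(triethylsilyl)oxy]octa-1,2,5-trien-4-yl 3-methylbutanoate | CC[Si](CC)(CC)OCC/C(C)=C(\[C@@H](OC(=O)CC(C)C)C=C=C)[C@@H](C)CCC=C(C)C | intermediate
16 | (4S,5Z)-6-methyl-5-[(2S)-6-methylhept-5-en-2-yl]-8-oxoocta-1,2,5-trien-4-yl 3-methylbutanoate | O=CC/C(C)=C(\[C@@H](OC(=O)CC(C)C)C=C=C)[C@@H](C)CCC=C(C)C | intermediate
17 | (3aR,4S,7aR)-6-methyl-3-methylidene-5-[(2S)-6-methylhept-5-en-2-yl]-2-oxo-2,3,3a,4,7,7a-hexahydro-1-benzofuran-4-yl 3-methylbutanoate | C=C1C(=O)O[C@@H]2CC(C)=C([C@@H](C)CCC=C(C)C)[C@@H](OC(=O)CC(C)C)[C@H]12 | intermediate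
18 | (3aR,4S,7aR)-5-[(2S)-5,6-dihydroxy-6-methylheptan-2-yl]-6-methyl-3-methylidene-2-oxo-2,3,3a,4,7,7a-hexahydro-1-benzofuran-4-yl 3-methylbutanoate (side-chain C5 epimers) | C=C1C(=O)O[C@@H]2CC(C)=C([C@@H](C)CCC(O)C(C)(C)O)[C@@H](OC(=O)CC(C)C)[C@H]12 | intermediate (not isolated)
19 | (3aR,4S,7aR)-6-methyl-3-methylidene-2-oxo-5-[(2S)-5-oxopentan-2-yl]-2,3,3a,4,7,7a-hexahydro-1-benzofuran-4-yl 3-methylbutanoate | C=C1C(=O)O[C@@H]2CC(C)=C([C@@H](C)CCC=O)[C@@H](OC(=O)CC(C)C)[C@H]12 | intermediate
20 | (3aR,4S,7aR)-5-[(2S)-5-hydroxypentan-2-yl]-6-methyl-3-methylidene-2-oxo-2,3,3a,4,7,7a-hexahydro-1-benzofuran-4-yl 3-methylbutanoate | C=C1C(=O)O[C@@H]2CC(C)=C([C@@H](C)CCCO)[C@@H](OC(=O)CC(C)C)[C@H]12 | target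

**Step count and risks**
Total: 11 steps. Longest linear sequence: 11 steps (1 → 20 through steps 1–11), or 10 counted from (S)-citronellic acid 3.

Most likely to fail, first: step 9. The doubly activated (allylic and allenylic) isovalerate may ionise or migrate on zerovalent ruthenium at 120 °C, the skipped enal may slip into conjugation or lose CO, and the 4,3a-trans/3a,7a-cis outcome is a conformational prediction, not a precedent for this substitution pattern. The fallback moves the acylation behind the ring formation and uses an ether that cannot ionise. It sets out from 14. TBSOTf and 2,6-lutidine give the bis-silyl ether F1. IBX in DMSO converts only the primary TES ether and gives the silyloxy allenyl aldehyde F2. Stoichiometric Mo(CO)6 with DMSO in toluene at 100 °C (no CO pressure) closes both rings to the bicyclic silyl ether F3. HF·pyridine frees the C4 alcohol F4, and isovaleric anhydride with DMAP brings the route back at 17.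

Second: step 4. The acetylide may deprotonate the γ-positions of the hindered unsaturated lactone instead of adding, and any enynone freed before silylation can take up a second acetylide. The fallback sets out from 7. MeNH(OMe)·HCl with Me2AlCl in CH2Cl2 opens the lactone to the hydroxy Weinreb amide F5. TESCl and imidazole give the silylated Weinreb amide F6. The chelated tetrahedral adduct of F6 with acetylide 9 cannot over-add and collapses on work-up to 12.

Third: step 3. Hot acid may leave β,γ-unsaturated isomers of the lactone or attack the side-chain alkene. The fallback replaces the E1 dehydration by a base-mediated E1cB elimination. It sets out from 6, isolated after the methanol stage. Ac2O, DMAP and Et3N give the tertiary acetate F7, and DBU in toluene at 60 °C eliminates acetic acid to come back at 7.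

**Further compounds**
F1 | step 9 | (4S,5Z)-4-[(tert-butyldimethylsilyl)oxy]-6-methyl-5-[(2S)-6-methylhept-5-en-2-yl]-8-[(triethylsilyl)oxy]octa-1,2,5-triene | CC[Si](CC)(CC)OCC/C(C)=C(\[C@@H](O[Si](C)(C)C(C)(C)C)C=C=C)[C@@H](C)CCC=C(C)C
F2 | step 9 | (3Z,5S)-5-[(tert-butyldimethylsilyl)oxy]-3-methyl-4-[(2S)-6-methylhept-5-en-2-yl]octa-3,6,7-trienal | O=CC/C(C)=C(\[C@@H](O[Si](C)(C)C(C)(C)C)C=C=C)[C@@H](C)CCC=C(C)C
F3 | step 9 | (3aR,4S,7aR)-4-[(tert-butyldimethylsilyl)oxy]-6-methyl-3-methylidene-5-[(2S)-6-methylhept-5-en-2-yl]-3a,4,7,7a-tetrahydro-1-benzofuran-2(3H)-one | C=C1C(=O)O[C@@H]2CC(C)=C([C@@H](C)CCC=C(C)C)[C@@H](O[Si](C)(C)C(C)(C)C)[C@H]12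
F4 | step 9 | (3aS,4S,7aR)-4-hydroxy-6-methyl-3-methylidene-5-[(2S)-6-methylhept-5-en-2-yl]-3a,4,7,7a-tetrahydro-1-benzofuran-2(3H)-one | C=C1C(=O)O[C@@H]2CC(C)=C([C@@H](C)CCC=C(C)C)[C@@H](O)[C@H]12
F5 | step 4 | (2Z)-5-hydroxy-N-methoxy-N,3-dimethyl-2-[(2S)-6-methylhept-5-en-2-yl]pent-2-enamide | OCC/C(C)=C(\C(=O)N(C)OC)[C@@H](C)CCC=C(C)C
F6 | step 4 | (2Z)-N-methoxy-N,3-dimethyl-2-[(2S)-6-methylhept-5-en-2-yl]-5-[(triethylsilyl)oxy]pent-2-enamide | CC[Si](CC)(CC)OCC/C(C)=C(\C(=O)N(C)OC)[C@@H](C)CCC=C(C)C
F7 | step 3 | 4-methyl-3-[(2S)-6-methylhept-5-en-2-yl]-2-oxooxan-4-yl acetate (C3/C4 mixture) | CC(=O)OC1(C)CCOC(=O)C1[C@@H](C)CCC=C(C)C
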